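**Retrosynthetic overview**
- Last bonds: the C9–O ester to the C21 (2Z,6Z,10Z)-triene acid, then the C8–O ester to PMB-protected 2-(hydroxymethyl)acrylic acid; the C14 aldehyde and the acrylate OH are unveiled at the end.
- Ten-membered carbocycle: ring-closing metathesis at C1=C10 on the preformed lactone; the ring size enforces the ring-cis alkene.
- Lactone: a new stereoconvergent C6–O allylic lactonisation of the indium Barbier adduct (C6–C7 bond) of an (E)-enal and a (Z)-2-(bromomethyl)enoate; C6 is fixed in this C–O step.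
- C8/C9 come from an Evans syn-glycolate aldol on a 2-(silyloxymethyl)acrolein, followed by Morita–Baylis–Hillman reaction and bromination; the side-chain acid comes from neryl acetate by two (Z)-selective phosphonate olefinations.
- Ring order: γ-lactone first (step 14), ten-membered carbocycle second (step 16).

Assumption: germacrane numbering (C1–C15) of the target is used for the core; NAP = naphthalen-2-ylmethyl, TBS = tert-butyldimethylsilyl, TBDPS = tert-butyldiphenylsilyl, PMB = 4-methoxybenzyl; the carbinol epimers of the Morita–Baylis–Hillman adduct are carried on together because that centre is removed in the next step.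

**Enal fragment**

Step 1
Reactants: 1 hex-1-en-5-yne
Product: 4 (2E)-3-methylhepta-2,6-dien-1-ol, via alkenylalane 2 (not isolated), via lithium alkenylalanate 3 (not isolated)
Conditions: AlMe3 (2 equiv), Cp2ZrCl2 (0.25 equiv), CH2Cl2, 0 °C → rt; n-BuLi, THF, −78 °C; (CH2O)n, −78 °C → rt; aq. HCl
Reagents that add atoms: trimethylaluminium C[Al](C)C; formaldehyde (as paraformaldehyde) C=O
Why: Negishi zirconium-catalysed carboalumination adds Me–Al syn across the alkyne only, and the ate complex is hydroxymethylated with retention, which fixes the 4E trisubstituted alkene.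

Step 2
Reactants: 4 (2E)-3-methylhepta-2,6-dien-1-ol
Product: 5 (2E)-3-methylhepta-2,6-dienal
Conditions: MnO2 (15 equiv), CH2Cl2, rt
Reagents that add atoms: none
Why: MnO2 allylic oxidation gives the enal without E/Z erosion.

**Glycolate imide**

Step 3
Reactants: 6 naphthalen-2-ylmethanol; 7 bromoacetic acid
Product: 8 2-(naphthalen-2-ylmethoxy)acetic acid
Conditions: NaH (2.2 equiv), THF, 0 → 60 °C; aq. HCl
Reagents that add atoms: none
Why: Williamson ether synthesis of the alkoxide on the bromoacetate salt.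

Step 4
Reactants: 8 2-(naphthalen-2-ylmethoxy)acetic acid; 9 (4R)-4-benzyl-1,3-oxazolidin-2-one
Product: 11 (4R)-4-benzyl-3-[2-(naphthalen-2-ylmethoxy)acetyl]-1,3-oxazolidin-2-one, via mixed pivalic anhydride 10 (not isolated)
Conditions: PivCl, Et3N, THF, −20 °C; then 9, LiCl, −20 °C → rt
Reagents that add atoms: none
Why: N-acylation of the Evans oxazolidinone through the pivalic mixed anhydride under LiCl/Et3N activation.

**Core fragment up to the allyl bromide**

Step 5
Reactants: 12 2-methylidenepropane-1,3-diol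
Product: 13 2-[(TBDPS-oxy)methyl]prop-2-en-1-ol
Conditions: NaH (1.0 equiv), THF, 0 °C; TBDPSCl (1.0 equiv), 0 °C → rt
Reagents that add atoms: tert-butyl(chloro)diphenylsilane CC(C)(C)[Si](Cl)(c1ccccc1)c1ccccc1
Why: Monosilylation of the symmetric diol through its monosodium alkoxide.

Step 6
Reactants: 13 2-[(TBDPS-oxy)methyl]prop-2-en-1-ol
Product: 14 2-[(TBDPS-oxy)methyl]prop-2-enal
Conditions: MnO2, CH2Cl2, rt
Reagents that add atoms: none
Why: MnO2 allylic oxidation to the non-enolisable 2-substituted acrolein.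

Step 7
Reactants: 11 (4R)-4-benzyl-3-[2-(naphthalen-2-ylmethoxy)acetyl]-1,3-oxazolidin-2-one; 14 2-[(TBDPS-oxy)methyl]prop-2-enal
Product: 16 (4R)-4-benzyl-3-[(2R,3S)-3-hydroxy-2-(naphthalen-2-ylmethoxy)-4-(TBDPS-oxymethyl)pent-4-enoyl]-1,3-oxazolidin-2-one, via dibutylboron enolate 15 (not isolated)
Conditions: Bu2BOTf, Et3N, CH2Cl2, −78 → 0 °C; 14, −78 → 0 °C; pH 7 buffer, MeOH, 30% H2O2, 0 °C
Reagents that add atoms: none
Why: Evans boron syn-glycolate aldol reaction, in which the (Z)-enolate reacts through a Zimmerman–Traxler chair on the face away from the benzyl group of the (R)-auxiliary and sets C8 and C9 (8S,9S in the target) with the two oxygens already differentiated.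

Step 8
Reactants: 16 syn-aldol adduct
Product: 17 (4R)-4-benzyl-3-[(2R,3S)-3-(TBS-oxy)-2-(naphthalen-2-ylmethoxy)-4-(TBDPS-oxymethyl)pent-4-enoyl]-1,3-oxazolidin-2-one
Conditions: TBSOTf, 2,6-lutidine, CH2Cl2, −78 → 0 °C
Reagents that add atoms: tert-butyldimethylsilyl trifluoromethanesulfonate CC(C)(C)[Si](C)(C)OS(=O)(=O)C(F)(F)F
Why: Silylation with the silyl triflate masks C9–OH for the bromination and lactonisation steps.

Step 9
Reactants: 17 silylated aldol imide
Product: 18 (2S,3S)-3-(TBS-oxy)-2-(naphthalen-2-ylmethoxy)-4-(TBDPS-oxymethyl)pent-4-en-1-ol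
Conditions: LiBH4, MeOH (1.1 equiv), THF, 0 °C
Reagents that add atoms: none
Why: Reductive cleavage of the Evans imide by LiBH4 gives the primary alcohol and returns the auxiliary.

Step 10
Reactants: 18 primary alcohol
Product: 19 (2R,3S)-3-(TBS-oxy)-2-(naphthalen-2-ylmethoxy)-4-(TBDPS-oxymethyl)pent-4-enal
Conditions: Dess–Martin periodinane, CH2Cl2, 0 °C → rt
Reagents that add atoms: none
Why: Dess–Martin oxidation under non-basic conditions keeps the α-alkoxy stereocentre intact.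

Step 11
Reactants: 19 α-alkoxy aldehyde; 20 methyl acrylate
Product: 21 methyl (4S,5S)-3-hydroxy-2-methylidene-4-(naphthalen-2-ylmethoxy)-5-(TBS-oxy)-6-(TBDPS-oxymethyl)hept-6-enoate (C3 epimers)
Conditions: DABCO (1.0 equiv), 20 (neat, 10 equiv), rt, 48 h
Reagents that add atoms: none
Why: Morita–Baylis–Hillman reaction, which is fast for α-alkoxy aldehydes; the new carbinol centre is destroyed in step 12.

Step 12
Reactants: 21 Morita–Baylis–Hillman adduct
Product: 22 methyl (2Z,4S,5S)-2-(bromomethyl)-4-(naphthalen-2-ylmethoxy)-5-(TBS-oxy)-6-(TBDPS-oxymethyl)hepta-2,6-dienoate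
Conditions: NBS, Me2S, CH2Cl2, 0 °C → rt
Reagents that add atoms: N-bromosuccinimide O=C1CCC(=O)N1Br
Why: Corey–Kim-type bromination with allylic transposition (SN2′) gives the thermodynamically preferred (Z)-2-(bromomethyl)enoate, with C8 trans to the ester.

**Coupling, lactone, carbocycle**

Step 13
Reactants: 22 allyl bromide; 5 (2E)-3-methylhepta-2,6-dienal
Product: 24 methyl (3S,4S,5E)-4-hydroxy-6-methyl-2-methylidene-3-[(1S,2S)-1-(naphthalen-2-ylmethoxy)-2-(TBS-oxy)-3-(TBDPS-oxymethyl)but-3-en-1-yl]deca-5,9-dienoate, via allylindium dibromide 23 (not isolated)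
Conditions: indium powder (1.5 equiv), THF/H2O (1:1), rt
Reagents that add atoms: none
Why: Indium-mediated Barbier allylation, in which γ-attack of the (Z)-allylindium through a chair transition state forms C6–C7 and the exocyclic methylene, gives mainly the 6,7-syn adduct (6S), and sets C7 (7S) by attack anti to the bulky C9 branch of the A(1,3)-locked C8 centre, the sense also expected for indium chelation by the C8 ether.

Step 14
Reactants: 24 Barbier hydroxy ester
Product: 25 (4S,5R)-3-methylidene-5-[(1E)-2-methylhexa-1,5-dien-1-yl]-4-[(1S,2S)-1-(naphthalen-2-ylmethoxy)-2-(TBS-oxy)-3-(TBDPS-oxymethyl)but-3-en-1-yl]oxolan-2-one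
Conditions: Ca(NTf2)2 (5 mol%), nBu4NPF6 (5 mol%), CH2Cl2, 0 °C → rt
Reagents that add atoms: none
Why: Proposed new method: stereoconvergent cationic allylic lactonisation, in which the calcium Lewis acid ionises the secondary γ,γ-disubstituted allylic C6 carbinol to a configurationally stable (E)-allyl cation that is captured 5-exo at C6 by the ester carbonyl oxygen, and the dialkoxycarbenium ion collapses to the lactone with loss of methanol; because both C6 epimers (and any cis-lactone from ordinary acyl transfer, which re-ionises) pass through the same cation, the more stable 6,7-trans lactone (6R) forms whatever the Barbier selectivity at C6, so the C–O bond formation sets C6; the closest known reactions are the Brønsted-acid-catalysed allylboration/lactonisation of 2-alkoxycarbonylallylboronates with electron-rich aryl aldehydes, where benzylic ionisation gives trans-lactones, and Ca(NTf2)2-catalysed dehydrative substitution of allylic alcohols.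

Step 15
Reactants: 25 trans-lactone silyl ether
Product: 26 (4S,5R)-4-[(1S,2S)-2-hydroxy-1-(naphthalen-2-ylmethoxy)-3-(TBDPS-oxymethyl)but-3-en-1-yl]-3-methylidene-5-[(1E)-2-methylhexa-1,5-dien-1-yl]oxolan-2-one
Conditions: 48% aq. HF, MeCN, 0 °C
Reagents that add atoms: none
Why: Selective desilylation, because aqueous HF cleaves the secondary TBS ether much faster than the primary TBDPS ether.

Step 16
Reactants: 26 lactone diene
Product: 27 (6R,7S,8S,9S)-9-hydroxy-8-(naphthalen-2-ylmethoxy)-14-(TBDPS-oxy)germacra-1(10),4,11(13)-trien-12,6-olide (4E; 1(10) ring-cis)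
Conditions: second-generation Hoveyda–Grubbs catalyst RuCl2(H2IMes)(=CH-C6H4-2-OiPr) (15 mol%), 1,4-benzoquinone (30 mol%), PhMe (1 mmol per litre), 90 °C, Ar sparge
Reagents that add atoms: none
Why: Ring-closing metathesis, in which the ruthenium carbene formed at the C1 vinyl group closes onto the 1,1-disubstituted C10 alkene, assisted by the free allylic C9–OH, and the ten-membered ring can hold the new trisubstituted alkene only in the required ring-cis geometry (C2 cis to C9).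

**Side-chain acid**

Step 17
Reactants: 28 neryl acetate
Product: 29 (2Z)-5-(3,3-dimethyloxiran-2-yl)-3-methylpent-2-en-1-yl acetate
Conditions: mCPBA (1.05 equiv), CH2Cl2, 0 °C
Reagents that add atoms: 3-chloroperoxybenzoic acid O=C(OO)c1cccc(Cl)c1
Why: Prilezhaev epoxidation, selective for the distal alkene because the 2,3-alkene is deactivated by the allylic acetate.

Step 18
Reactants: 29 epoxide
Product: 30 (2Z)-3-methyl-6-oxohex-2-en-1-yl acetate
Conditions: HIO4·2H2O, THF/Et2O, 0 °C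
Reagents that add atoms: none
Why: Periodic acid opens the epoxide and cleaves the resulting glycol (Malaprade-type cleavage) to the aldehyde.

Step 19
Reactants: 31 methyl 2-[bis(2,2,2-trifluoroethoxy)phosphoryl]acetate; 32 3-bromo-1,1-dimethoxypropane
Product: 33 methyl 2-[bis(2,2,2-trifluoroethoxy)phosphoryl]-5,5-dimethoxypentanoate
Conditions: NaH, NaI (cat.), DMSO, rt → 50 °C
Reagents that add atoms: none
Why: SN2 C-alkylation of the phosphonoacetate anion.

Step 20
Reactants: 30 (2Z)-3-methyl-6-oxohex-2-en-1-yl acetate; 33 alkylated phosphonate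
Product: 34 methyl (2Z,6Z)-8-acetoxy-2-(3,3-dimethoxypropyl)-6-methylocta-2,6-dienoate
Conditions: KN(SiMe3)2, 18-crown-6, THF, −78 °C; then 30
Reagents that add atoms: none
Why: Still–Gennari olefination gives the (Z)-trisubstituted enoate (ester cis to the chain), which later places CH2OAc cis to C8′.

Step 21
Reactants: 34 Z-enoate
Product: 35 (2Z,6Z)-2-(3,3-dimethoxypropyl)-6-methylocta-2,6-diene-1,8-diol
Conditions: i-Bu2AlH (5 equiv), CH2Cl2, −78 → 0 °C; potassium sodium tartrate work-up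
Reagents that add atoms: none
Why: Hydride reduction of the enoate to the allylic alcohol with concurrent cleavage of the acetate, leaving acetal and alkene geometry untouched.

Step 22
Reactants: 35 diol
Product: 36 (2Z,6Z)-2-(3,3-dimethoxypropyl)-6-methylocta-2,6-diene-1,8-diyl diacetate
Conditions: Ac2O, pyridine, DMAP (cat.), CH2Cl2, 0 °C → rt
Reagents that add atoms: acetic anhydride CC(=O)OC(C)=O
Why: DMAP-catalysed acetylation of both primary alcohols installs the two acetates of the target.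

Step 23
Reactants: 36 diacetate acetal
Product: 37 (2Z,6Z)-6-methyl-2-(3-oxopropyl)octa-2,6-diene-1,8-diyl diacetate
Conditions: PPTS (cat.), acetone/H2O (10:1), 50 °C
Reagents that add atoms: water O
Why: Mild acid-catalysed acetal hydrolysis that the allylic acetates survive.

Step 24
Reactants: 38 3-bromobut-3-en-1-ol
Product: 39 4-methyl-3-methylidenepentan-1-ol
Conditions: i-PrMgCl (2.3 equiv), Fe(acac)3 (5 mol%), THF/NMP, 0 °C; aq. HCl
Reagents that add atoms: isopropylmagnesium chloride CC(C)[Mg]Cl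
Why: Iron-catalysed Kumada cross-coupling of the alkenyl bromide with the secondary Grignard reagent after alkoxide formation.

Step 25
Reactants: 39 4-methyl-3-methylidenepentan-1-ol
Product: 40 5-iodo-2-methyl-3-methylidenepentane
Conditions: I2, PPh3, imidazole, CH2Cl2, 0 °C → rt
Reagents that add atoms: iodine II
Why: Appel iodination of the primary alcohol.

Step 26
Reactants: 41 diphenyl phosphonate; 42 tert-butyl bromoacetate
Product: 43 tert-butyl 2-(diphenoxyphosphoryl)acetate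
Conditions: Et3N, CH2Cl2, 0 °C → rt
Reagents that add atoms: none
Why: Michaelis–Becker-type P-alkylation gives the Ando diaryl phosphonoacetate.

Step 27
Reactants: 43 tert-butyl 2-(diphenoxyphosphoryl)acetate; 40 5-iodo-2-methyl-3-methylidenepentane
Product: 44 tert-butyl 2-(diphenoxyphosphoryl)-6-methyl-5-methylideneheptanoate
Conditions: NaH, DMSO, rt → 50 °C
Reagents that add atoms: none
Why: SN2 C-alkylation of the phosphonoacetate anion with the primary iodide.

Step 28
Reactants: 37 aldehyde diacetate; 44 alkylated Ando phosphonate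
Product: 45 tert-butyl (2Z,6Z,10Z)-12-acetoxy-6-(acetoxymethyl)-10-methyl-2-(4-methyl-3-methylidenepentyl)dodeca-2,6,10-trienoate
Conditions: NaH, THF, −78 °C; then 37, −78 → −20 °C
Reagents that add atoms: none
Why: Ando (Z)-selective Horner–Wadsworth–Emmons olefination places the carboxyl group cis to C4′.

Step 29
Reactants: 45 tert-butyl ester
Product: 47 (2Z,6Z,10Z)-12-acetoxy-6-(acetoxymethyl)-10-methyl-2-(4-methyl-3-methylidenepentyl)dodeca-2,6,10-trienoic acid, via trimethylsilyl ester 46 (not isolated)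
Conditions: TMSOTf, 2,6-lutidine, CH2Cl2, 0 °C; then pH 4 buffer
Reagents that add atoms: none
Why: Silyl-triflate-mediated tert-butyl ester cleavage (loss of isobutene, then silyl ester hydrolysis) leaves the acetates, alkenes and Z-enoate untouched.

**Acrylic acid**

Step 30
Reactants: 48 2-(bromomethyl)prop-2-enoic acid; 49 (4-methoxyphenyl)methanol
Product: 50 2-[(4-methoxybenzyloxy)methyl]prop-2-enoic acid
Conditions: NaH (2.2 equiv), THF, 0 °C → rt; aq. HCl
Reagents that add atoms: none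
Why: Williamson etherification at the allylic bromide of the carboxylate salt.

**Endgame**

Step 31
Reactants: 27 macrocyclic C9 alcohol; 47 side-chain acid
Product: 52 (6R,7S,8S,9S)-9-O-acyl derivative of 27 (acyl = residue of 47), via mixed trichlorobenzoic anhydride 51 (not isolated)
Conditions: 47 (1.5 equiv), 2,4,6-trichlorobenzoyl chloride, Et3N, PhMe, rt; then 27, 70 °C
Reagents that add atoms: none
Why: Yamaguchi mixed-anhydride esterification run hot without DMAP, the conditions that acylate hindered secondary alcohols with angelate-type (Z)-2-alkyl-2-enoic acids without Z-to-E isomerisation; C9 is retained.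

Step 32
Reactants: 52 C9 ester
Product: 53 (6R,7R,8S,9S)-9-acyloxy-8-hydroxy-14-(TBDPS-oxy)germacra-1(10),4,11(13)-trien-12,6-olide
Conditions: DDQ (3 equiv), CH2Cl2/pH 7 buffer (10:1), rt
Reagents that add atoms: none
Why: Oxidative cleavage of the NAP ether by DDQ frees C8–OH while C14 stays silylated.

Step 33
Reactants: 53 C8 alcohol; 50 2-[(4-methoxybenzyloxy)methyl]prop-2-enoic acid
Product: 55 (6R,7S,8S,9S)-9-acyloxy-8-{2-[(4-methoxybenzyloxy)methyl]acryloyloxy}-14-(TBDPS-oxy)germacra-1(10),4,11(13)-trien-12,6-olide, via O-acylisourea 54 (not isolated)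
Conditions: 50, EDC·HCl, DMAP (0.2 equiv), CH2Cl2, 0 °C → rt
Reagents that add atoms: none
Why: Steglich esterification of C8–OH, done before C14 is oxidised so that no 8,14-hemiacetal can form.

Step 34
Reactants: 55 diester silyl ether
Product: 56 14-hydroxy compound (TBDPS removed from 55)
Conditions: HF·pyridine, pyridine, THF, 0 °C → rt
Reagents that add atoms: none
Why: Fluoride-mediated desilylation of the primary allylic TBDPS ether.

Step 35
Reactants: 56 C14 allylic alcohol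
Product: 57 14-oxo compound (PMB ether of the target)
Conditions: MnO2, CH2Cl2, rt
Reagents that add atoms: none
Why: MnO2 allylic oxidation of the only free allylic alcohol gives the thermodynamically preferred enal geometry already present.

Step 36
Reactants: 57 PMB ether of the target
Product: 58 CNP0240680.3
Conditions: DDQ (1.5 equiv), CH2Cl2/pH 7 buffer (10:1), 0 °C → rt
Reagents that add atoms: none
Why: DDQ oxidative cleavage of the PMB ether liberates the 2-(hydroxymethyl)acrylate under neutral conditions.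

**Compound list**

1 | hex-1-en-5-yne | C=CCCC#C | starting material
2 | dimethyl[(1E)-2-methylhexa-1,5-dien-1-yl]alumane | C=CCC/C(C)=C/[Al](C)C | intermediate
3 | lithium butyl(dimethyl)[(1E)-2-methylhexa-1,5-dien-1-yl]aluminate | [Li+].C=CCC/C(C)=C/[Al-](C)(C)CCCC | intermediate
4 | (2E)-3-methylhepta-2,6-dien-1-ol | C=CCC/C(C)=C/CO | intermediate
5 | (2E)-3-methylhepta-2,6-dienal | C=CCC/C(C)=C/C=O | intermediate
6 | naphthalen-2-ylmethanol | OCc1ccc2ccccc2c1 | starting material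
7 | bromoacetic acid | OC(=O)CBr | starting material
8 | 2-(naphthalen-2-ylmethoxy)acetic acid | OC(=O)COCc1ccc2ccccc2c1 | intermediate
9 | (4R)-4-benzyl-1,3-oxazolidin-2-one | O=C1OC[C@@H](Cc2ccccc2)N1 | starting material
10 | 2-(naphthalen-2-ylmethoxy)acetic pivalic anhydride | CC(C)(C)C(=O)OC(=O)COCc1ccc2ccccc2c1 | intermediate
11 | (4R)-4-benzyl-3-[2-(naphthalen-2-ylmethoxy)acetyl]-1,3-oxazolidin-2-one | O=C(COCc1ccc2ccccc2c1)N1C(=O)OC[C@H]1Cc1ccccc1 | intermediate
12 | 2-methylidenepropane-1,3-diol | C=C(CO)CO | starting material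
13 | 2-[(TBDPS-oxy)methyl]prop-2-en-1-ol | C=C(CO)CO[Si](c1ccccc1)(c1ccccc1)C(C)(C)C | intermediate
14 | 2-[(TBDPS-oxy)methyl]prop-2-enal | C=C(C=O)CO[Si](c1ccccc1)(c1ccccc1)C(C)(C)C | intermediate
15 | (Z)-dibutylboron enolate of 11 | CCCCB(CCCC)O/C(=C\OCc1ccc2ccccc2c1)N1C(=O)OC[C@H]1Cc1ccccc1 | intermediate
16 | (4R)-4-benzyl-3-[(2R,3S)-3-hydroxy-2-(naphthalen-2-ylmethoxy)-4-(TBDPS-oxymethyl)pent-4-enoyl]-1,3-oxazolidin-2-one | O=C([C@H](OCc1ccc2ccccc2c1)[C@@H](O)C(=C)CO[Si](c1ccccc1)(c1ccccc1)C(C)(C)C)N1C(=O)OC[C@H]1Cc1ccccc1 | intermediate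
17 | (4R)-4-benzyl-3-[(2R,3S)-3-(TBS-oxy)-2-(naphthalen-2-ylmethoxy)-4-(TBDPS-oxymethyl)pent-4-enoyl]-1,3-oxazolidin-2-one | O=C([C@H](OCc1ccc2ccccc2c1)[C@@H](O[Si](C)(C)C(C)(C)C)C(=C)CO[Si](c1ccccc1)(c1ccccc1)C(C)(C)C)N1C(=O)OC[C@H]1Cc1ccccc1 | intermediate
18 | (2S,3S)-3-(TBS-oxy)-2-(naphthalen-2-ylmethoxy)-4-(TBDPS-oxymethyl)pent-4-en-1-ol | OC[C@H](OCc1ccc2ccccc2c1)[C@@H](O[Si](C)(C)C(C)(C)C)C(=C)CO[Si](c1ccccc1)(c1ccccc1)C(C)(C)C | intermediate
19 | (2R,3S)-3-(TBS-oxy)-2-(naphthalen-2-ylmethoxy)-4-(TBDPS-oxymethyl)pent-4-enal | O=C[C@H](OCc1ccc2ccccc2c1)[C@@H](O[Si](C)(C)C(C)(C)C)C(=C)CO[Si](c1ccccc1)(c1ccccc1)C(C)(C)C | intermediate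
20 | methyl acrylate | C=CC(=O)OC | starting material
21 | methyl (4S,5S)-3-hydroxy-2-methylidene-4-(naphthalen-2-ylmethoxy)-5-(TBS-oxy)-6-(TBDPS-oxymethyl)hept-6-enoate, C3 epimers | COC(=O)C(=C)C(O)[C@H](OCc1ccc2ccccc2c1)[C@@H](O[Si](C)(C)C(C)(C)C)C(=C)CO[Si](c1ccccc1)(c1ccccc1)C(C)(C)C | intermediate
22 | methyl (2Z,4S,5S)-2-(bromomethyl)-4-(naphthalen-2-ylmethoxy)-5-(TBS-oxy)-6-(TBDPS-oxymethyl)hepta-2,6-dienoate | COC(=O)/C(CBr)=C/[C@H](OCc1ccc2ccccc2c1)[C@@H](O[Si](C)(C)C(C)(C)C)C(=C)CO[Si](c1ccccc1)(c1ccccc1)C(C)(C)C | intermediate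
23 | allylindium dibromide from 22 (drawn as one component of the sesquibromide) | COC(=O)/C(C[In](Br)Br)=C/[C@H](OCc1ccc2ccccc2c1)[C@@H](O[Si](C)(C)C(C)(C)C)C(=C)CO[Si](c1ccccc1)(c1ccccc1)C(C)(C)C | intermediate
24 | methyl (3S,4S,5E)-4-hydroxy-6-methyl-2-methylidene-3-[(1S,2S)-1-(naphthalen-2-ylmethoxy)-2-(TBS-oxy)-3-(TBDPS-oxymethyl)but-3-en-1-yl]deca-5,9-dienoate (germacrane 6S,7S,8S,9S) | COC(=O)C(=C)[C@@H]([C@@H](O)/C=C(\C)CCC=C)[C@H](OCc1ccc2ccccc2c1)[C@@H](O[Si](C)(C)C(C)(C)C)C(=C)CO[Si](c1ccccc1)(c1ccccc1)C(C)(C)C | intermediate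
25 | (4S,5R)-3-methylidene-5-[(1E)-2-methylhexa-1,5-dien-1-yl]-4-[(1S,2S)-1-(naphthalen-2-ylmethoxy)-2-(TBS-oxy)-3-(TBDPS-oxymethyl)but-3-en-1-yl]oxolan-2-one (germacrane 6R,7S,8S,9S) | C=C1C(=O)O[C@H](/C=C(\C)CCC=C)[C@H]1[C@H](OCc1ccc2ccccc2c1)[C@@H](O[Si](C)(C)C(C)(C)C)C(=C)CO[Si](c1ccccc1)(c1ccccc1)C(C)(C)C | intermediate
26 | (4S,5R)-4-[(1S,2S)-2-hydroxy-1-(naphthalen-2-ylmethoxy)-3-(TBDPS-oxymethyl)but-3-en-1-yl]-3-methylidene-5-[(1E)-2-methylhexa-1,5-dien-1-yl]oxolan-2-one | C=C1C(=O)O[C@H](/C=C(\C)CCC=C)[C@H]1[C@H](OCc1ccc2ccccc2c1)[C@@H](O)C(=C)CO[Si](c1ccccc1)(c1ccccc1)C(C)(C)C | intermediate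
27 | (6R,7S,8S,9S)-9-hydroxy-8-(naphthalen-2-ylmethoxy)-14-(TBDPS-oxy)germacra-1(10),4,11(13)-trien-12,6-olide (4E; 1(10) ring-cis) | C(O[C@H]1[C@H]2C(=C)C(=O)O[C@@H]2/C=C(\C)CC/C=C(/CO[Si](c2ccccc2)(c2ccccc2)C(C)(C)C)[C@@H]1O)c1ccc2ccccc2c1 | intermediate
28 | neryl acetate, (2Z)-3,7-dimethylocta-2,6-dien-1-yl acetate | CC(C)=CCC/C(C)=C\COC(C)=O | starting material
29 | (2Z)-5-(3,3-dimethyloxiran-2-yl)-3-methylpent-2-en-1-yl acetate (racemic epoxide) | CC1(C)OC1CC/C(C)=C\COC(C)=O | intermediate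
30 | (2Z)-3-methyl-6-oxohex-2-en-1-yl acetate | O=CCC/C(C)=C\COC(C)=O | intermediate
31 | methyl 2-[bis(2,2,2-trifluoroethoxy)phosphoryl]acetate | COC(=O)CP(=O)(OCC(F)(F)F)OCC(F)(F)F | starting material
32 | 3-bromo-1,1-dimethoxypropane | COC(CCBr)OC | starting material
33 | methyl 2-[bis(2,2,2-trifluoroethoxy)phosphoryl]-5,5-dimethoxypentanoate (racemic) | COC(=O)C(CCC(OC)OC)P(=O)(OCC(F)(F)F)OCC(F)(F)F | intermediate
34 | methyl (2Z,6Z)-8-acetoxy-2-(3,3-dimethoxypropyl)-6-methylocta-2,6-dienoate | COC(=O)/C(CCC(OC)OC)=C\CC/C(C)=C\COC(C)=O | intermediate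
35 | (2Z,6Z)-2-(3,3-dimethoxypropyl)-6-methylocta-2,6-diene-1,8-diol | OC/C(CCC(OC)OC)=C\CC/C(C)=C\CO | intermediate
36 | (2Z,6Z)-2-(3,3-dimethoxypropyl)-6-methylocta-2,6-diene-1,8-diyl diacetate | CC(=O)OC/C(CCC(OC)OC)=C\CC/C(C)=C\COC(C)=O | intermediate
37 | (2Z,6Z)-6-methyl-2-(3-oxopropyl)octa-2,6-diene-1,8-diyl diacetate | CC(=O)OC/C(CCC=O)=C\CC/C(C)=C\COC(C)=O | intermediate
38 | 3-bromobut-3-en-1-ol | C=C(Br)CCO | starting material
39 | 4-methyl-3-methylidenepentan-1-ol | C=C(CCO)C(C)C | intermediate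
40 | 5-iodo-2-methyl-3-methylidenepentane | C=C(CCI)C(C)C | intermediate
41 | diphenyl phosphonate (diphenyl phosphite) | O=[PH](Oc1ccccc1)Oc1ccccc1 | starting material
42 | tert-butyl bromoacetate | CC(C)(C)OC(=O)CBr | starting material
43 | tert-butyl 2-(diphenoxyphosphoryl)acetate | CC(C)(C)OC(=O)CP(=O)(Oc1ccccc1)Oc1ccccc1 | intermediate
44 | tert-butyl 2-(diphenoxyphosphoryl)-6-methyl-5-methylideneheptanoate (racemic) | CC(C)(C)OC(=O)C(CCC(=C)C(C)C)P(=O)(Oc1ccccc1)Oc1ccccc1 | intermediate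
45 | tert-butyl (2Z,6Z,10Z)-12-acetoxy-6-(acetoxymethyl)-10-methyl-2-(4-methyl-3-methylidenepentyl)dodeca-2,6,10-trienoate | CC(C)(C)OC(=O)/C(=C\CC/C(=C/CC/C(C)=C\COC(C)=O)COC(C)=O)CCC(=C)C(C)C | intermediate
46 | trimethylsilyl ester of 47 | C[Si](C)(C)OC(=O)/C(=C\CC/C(=C/CC/C(C)=C\COC(C)=O)COC(C)=O)CCC(=C)C(C)C | intermediate
47 | (2Z,6Z,10Z)-12-acetoxy-6-(acetoxymethyl)-10-methyl-2-(4-methyl-3-methylidenepentyl)dodeca-2,6,10-trienoic acid | OC(=O)/C(=C\CC/C(=C/CC/C(C)=C\COC(C)=O)COC(C)=O)CCC(=C)C(C)C | intermediate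
48 | 2-(bromomethyl)prop-2-enoic acid | C=C(CBr)C(=O)O | starting material
49 | (4-methoxyphenyl)methanol | COc1ccc(CO)cc1 | starting material
50 | 2-[(4-methoxybenzyloxy)methyl]prop-2-enoic acid | C=C(COCc1ccc(OC)cc1)C(=O)O | intermediate
51 | mixed anhydride of 47 and 2,4,6-trichlorobenzoic acid | O=C(OC(=O)c1c(Cl)cc(Cl)cc1Cl)/C(=C\CC/C(=C/CC/C(C)=C\COC(C)=O)COC(C)=O)CCC(=C)C(C)C | intermediate
52 | (6R,7S,8S,9S)-9-O-acyl derivative of 27 (acyl from 47) | C(O[C@H]1[C@H]2C(=C)C(=O)O[C@@H]2/C=C(\C)CC/C=C(/CO[Si](c2ccccc2)(c2ccccc2)C(C)(C)C)[C@@H]1OC(=O)/C(=C\CC/C(=C/CC/C(C)=C\COC(C)=O)COC(C)=O)CCC(=C)C(C)C)c1ccc2ccccc2c1 | intermediate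
53 | (6R,7R,8S,9S)-9-acyloxy-8-hydroxy-14-(TBDPS-oxy)germacra-1(10),4,11(13)-trien-12,6-olide | O[C@H]1[C@H]2C(=C)C(=O)O[C@@H]2/C=C(\C)CC/C=C(/CO[Si](c2ccccc2)(c2ccccc2)C(C)(C)C)[C@@H]1OC(=O)/C(=C\CC/C(=C/CC/C(C)=C\COC(C)=O)COC(C)=O)CCC(=C)C(C)C | intermediate
54 | O-acylisourea of 50 with EDC | C=C(COCc1ccc(OC)cc1)C(=O)OC(=NCC)NCCCN(C)C | intermediate
55 | 8-O-{2-[(4-methoxybenzyloxy)methyl]acryloyl} derivative of 53 | C=C(COCc1ccc(OC)cc1)C(=O)O[C@H]1[C@H]2C(=C)C(=O)O[C@@H]2/C=C(\C)CC/C=C(/CO[Si](c2ccccc2)(c2ccccc2)C(C)(C)C)[C@@H]1OC(=O)/C(=C\CC/C(=C/CC/C(C)=C\COC(C)=O)COC(C)=O)CCC(=C)C(C)C | intermediate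
56 | 14-hydroxy compound (55 without TBDPS) | C=C(COCc1ccc(OC)cc1)C(=O)O[C@H]1[C@H]2C(=C)C(=O)O[C@@H]2/C=C(\C)CC/C=C(/CO)[C@@H]1OC(=O)/C(=C\CC/C(=C/CC/C(C)=C\COC(C)=O)COC(C)=O)CCC(=C)C(C)C | intermediate
57 | 14-oxo compound, PMB ether of the target | C=C(COCc1ccc(OC)cc1)C(=O)O[C@H]1[C@H]2C(=C)C(=O)O[C@@H]2/C=C(\C)CC/C=C(/C=O)[C@@H]1OC(=O)/C(=C\CC/C(=C/CC/C(C)=C\COC(C)=O)COC(C)=O)CCC(=C)C(C)C | intermediate
58 | CNP0240680.3, (6R,7S,8S,9S)-9-acyloxy-8-[2-(hydroxymethyl)acryloyloxy]-14-oxogermacra-1(10),4,11(13)-trien-12,6-olide | C=C(CO)C(=O)O[C@H]1[C@H]2C(=C)C(=O)O[C@@H]2/C=C(\C)CC/C=C(/C=O)[C@@H]1OC(=O)/C(=C\CC/C(=C/CC/C(C)=C\COC(C)=O)COC(C)=O)CCC(=C)C(C)C | target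

**Totals and risks**

Total step count: 36 (core 18, enal 2, glycolate imide 2, side-chain acid 13, acrylic acid 1).
Longest linear sequence: 18 steps, from 12 to 58 (steps 5–16 and 31–36).

Step 14, the proposed new lactonisation. It may fail through E/Z scrambling at C4=C5, diene formation or loss of the NAP ether. The fallback uses known chemistry and sets out from 24: LiOH in THF/H2O at 0 °C hydrolyses the methyl ester to the hydroxy acid F1, and a Mitsunobu lactonisation (PPh3, DIAD, THF, 0 °C) displaces the activated allylic C6–OH by the carboxylate with inversion. This turns the 6,7-syn adduct into the trans-lactone 25, where the route is rejoined.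

Step 16, ring-closing metathesis on the strained lactone diene with a hindered 1,1-disubstituted alkene. The fallback closes the ten-membered ring before the lactone and sets out from the more flexible open chain 24: the same ruthenium catalyst gives the macrocyclic hydroxy ester F2, LiOH gives the macrocyclic hydroxy acid F3, and Mitsunobu lactonisation (PPh3, DIAD) inverts C6 to give the macrocyclic lactone silyl ether F4. Aqueous HF in MeCN then removes the TBS group and the route is rejoined at 27.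

Step 31, acylation of the hindered C9–OH with the isomerisation-prone Z acid. The fallback forms the side-chain C2′=C3′ alkene on the core instead and sets out from 44: TMSOTf/2,6-lutidine converts it to the phosphono acid F5, and EDC·HCl/DMAP couples this to 27 (phosphonoacetic acids acylate hindered alcohols readily) to give the phosphonoacetate ester F6. An intermolecular Ando olefination of this ester with aldehyde 37 (NaI, DBU, THF, 0 °C) gives the (Z)-enoate 52, where the route is rejoined.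

Further compounds
F1 | step 14 | (3S,4S,5E)-4-hydroxy-6-methyl-2-methylidene-3-[(1S,2S)-1-(naphthalen-2-ylmethoxy)-2-(TBS-oxy)-3-(TBDPS-oxymethyl)but-3-en-1-yl]deca-5,9-dienoic acid | OC(=O)C(=C)[C@@H]([C@@H](O)/C=C(\C)CCC=C)[C@H](OCc1ccc2ccccc2c1)[C@@H](O[Si](C)(C)C(C)(C)C)C(=C)CO[Si](c1ccccc1)(c1ccccc1)C(C)(C)C
F2 | step 16 | methyl (6S,7S,8S,9S)-6-hydroxy-8-(naphthalen-2-ylmethoxy)-9-(TBS-oxy)-14-(TBDPS-oxy)germacra-1(10),4,11(13)-trien-12-oate | COC(=O)C(=C)[C@H]1[C@@H](O)/C=C(\C)CC/C=C(/CO[Si](c2ccccc2)(c2ccccc2)C(C)(C)C)[C@H](O[Si](C)(C)C(C)(C)C)[C@H]1OCc1ccc2ccccc2c1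
F3 | step 16 | (6S,7S,8S,9S)-6-hydroxy-8-(naphthalen-2-ylmethoxy)-9-(TBS-oxy)-14-(TBDPS-oxy)germacra-1(10),4,11(13)-trien-12-oic acid | OC(=O)C(=C)[C@H]1[C@@H](O)/C=C(\C)CC/C=C(/CO[Si](c2ccccc2)(c2ccccc2)C(C)(C)C)[C@H](O[Si](C)(C)C(C)(C)C)[C@H]1OCc1ccc2ccccc2c1
F4 | step 16 | (6R,7S,8S,9S)-8-(naphthalen-2-ylmethoxy)-9-(TBS-oxy)-14-(TBDPS-oxy)germacra-1(10),4,11(13)-trien-12,6-olide | C(O[C@H]1[C@H]2C(=C)C(=O)O[C@@H]2/C=C(\C)CC/C=C(/CO[Si](c2ccccc2)(c2ccccc2)C(C)(C)C)[C@@H]1O[Si](C)(C)C(C)(C)C)c1ccc2ccccc2c1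
F5 | step 31 | 2-(diphenoxyphosphoryl)-6-methyl-5-methylideneheptanoic acid | OC(=O)C(CCC(=C)C(C)C)P(=O)(Oc1ccccc1)Oc1ccccc1
F6 | step 31 | 9-O-[2-(diphenoxyphosphoryl)-6-methyl-5-methylideneheptanoyl] derivative of 27 | C(O[C@H]1[C@H]2C(=C)C(=O)O[C@@H]2/C=C(\C)CC/C=C(/CO[Si](c2ccccc2)(c2ccccc2)C(C)(C)C)[C@@H]1OC(=O)C(CCC(=C)C(C)C)P(=O)(Oc1ccccc1)Oc1ccccc1)c1ccc2ccccc2c1
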